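## Retrosynthetic overview

- Numbering (carotenoid): ring C1 = CMe2, C2 = CH2, C3 = CHOH, C4 = CH2, C5 = methyl-bearing sp2 carbon, C6 = ring carbon carrying the alkyne; chain C7≡C8 … C8' = CHO.
- Polyene: C10'=C9', C12'=C11' and C11=C12 by three Wittig olefinations; C6–C7 by Sonogashira coupling of a C6 enol triflate with (2E)-3-methylpent-2-en-4-yn-1-ol.
- The only ring is formed once, in step 4, by an anionic [4+2] annulation: a sulfonyl carbanion at C5 of a C2–C5 chain adds to dimethylketene (C5–C6), and the enolate so formed closes C1–C2 on a primary bromide.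
- Enabling feature: C6 lies between the gem-dimethyl carbon C1 and the methyl-bearing C5, so C1–C6 is dimethylketene at the ketone oxidation level. C2–C3(O)–C4 is the skeleton of (R)-epibromohydrin, which supplies the only stereocentre; the phenylsulfonyl group on C5 is a temporary activating group.

Key step: step 4

Remark: the carbon that becomes sp2 C5 is carried as both epimers in 4, 5 and 8 to 11, which is of no consequence. The carbinol carbon keeps the spatial arrangement of 2 throughout; its descriptor reads S in 10 only because the sulfonyl-bearing carbon changes the priority order.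

## Route

Step 1
Reactants: 1 ethyl phenyl sulfone; 2 (R)-epibromohydrin
Product: 4 (2R)-1-bromo-4-(phenylsulfonyl)pentan-2-ol, via lithiated sulfone 3 (not isolated)
Conditions: n-BuLi (1.0 equiv), THF, −78 °C; BF3·OEt2 (1.1 equiv), then 2 (1.1 equiv), −78 °C, 1 h; H2O quench
Reagents that add atoms: none
Why: Epoxide-opening alkylation of an alpha-sulfonyl carbanion promoted by BF3·OEt2 should occur at the unsubstituted epoxide carbon faster than bromide displacement at −78 °C, the boron-bound alkoxide cannot close to a new epoxide, and the carbinol carbon is not a reacting centre, so its R configuration is that of 2.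

Step 2
Reactants: 4 (2R)-1-bromo-4-(phenylsulfonyl)pentan-2-ol
Product: 5 tert-butyl{[(2R)-1-bromo-4-(phenylsulfonyl)pentan-2-yl]oxy}dimethylsilane
Conditions: TBSOTf (1.2 equiv), 2,6-lutidine (1.5 equiv), CH2Cl2, −78 → 0 °C
Reagents that add atoms: tert-butyldimethylsilyl trifluoromethanesulfonate (TBSOTf), CC(C)(C)[Si](C)(C)OS(=O)(=O)C(F)(F)F
Why: Silylation of a secondary alcohol with a silyl triflate and a hindered pyridine base is fast at low temperature and too weakly basic to close the bromohydrin to an epoxide or to deprotonate the sulfone.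

Step 3
Reactants: 6 2-bromo-2-methylpropanoyl bromide
Product: 7 dimethylketene
Conditions: Zn dust (activated, 1.2 equiv), THF, 0 → 25 °C, N2; trap-to-trap transfer of 7 with THF into a −78 °C receiver, titrated and used at once
Reagents that add atoms: none
Why: Zinc-mediated 1,2-dehalogenation of an alpha-bromoacyl bromide is the classical ketene synthesis, and distilling the volatile ketene away from ZnBr2 gives a Lewis-acid-free solution that the carbanion of step 4 tolerates.

Step 4
Reactants: 5 tert-butyl{[(2R)-1-bromo-4-(phenylsulfonyl)pentan-2-yl]oxy}dimethylsilane; 7 dimethylketene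
Product: 10 (4S)-4-[(tert-butyldimethylsilyl)oxy]-2,2,6-trimethyl-6-(phenylsulfonyl)cyclohexan-1-one, via lithiated sulfone 8 (not isolated), via lithium enolate 9 (not isolated)
Conditions: n-BuLi (1.0 equiv), THF, −78 °C, 30 min; 7 (1.0 equiv, THF solution) dropwise, −78 °C, 30 min; then 25 °C, 16 h
Reagents that add atoms: none
Why: Proposed new method: the alpha-sulfonyl carbanion 8 adds to the carbonyl carbon of dimethylketene 7 (new bond C5–C6) and, because C5 thereby becomes quaternary, gives the fully substituted lithium enolate 9 as the only possible regioisomer; on warming, its carbon terminus C1 displaces the primary bromide at C2 (new bond C1–C2), so the ketene serves first as electrophile and then as nucleophile in an anionic [4+2] annulation. The closest known reaction types are the addition of organolithium reagents to ketenes, which gives regiodefined tetrasubstituted ketone enolates that are C-alkylated in the same flask, and the ring-closing C-alkylation of ketone enolates by a tethered primary bromide. The one ring closes in the 6-(enolendo)-exo-tet mode, which is geometrically allowed for a six-membered ring. No lasting stereocentre is created: the carbinol carbon is not a reacting centre and keeps the configuration of 2, and the sulfonyl-bearing carbon forms as both epimers and is erased in steps 5 and 6. The step needs C- over O-alkylation and a single addition of the ketene; the lithium counter-ion in THF without polar additive and the soft bromide leaving group favour C-alkylation, and slow addition of one equivalent of 7 at −78 °C to an amine-free carbanion keeps the carbanion in excess over the hindered enolate so that the enolate is not acylated further.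

Step 5
Reactants: 10 (4S)-4-[(tert-butyldimethylsilyl)oxy]-2,2,6-trimethyl-6-(phenylsulfonyl)cyclohexan-1-one
Product: 11 (4R)-4-[(tert-butyldimethylsilyl)oxy]-2,2,6-trimethylcyclohexan-1-one
Conditions: SmI2 (2.5 equiv), THF/MeOH (5:1), −78 °C, 20 min; aq. NH4Cl
Reagents that add atoms: none
Why: Reductive desulfonylation of a beta-keto sulfone by SmI2 (two single-electron transfers, loss of benzenesulfinate, protonation by methanol) removes the temporary activating group without touching the silyl ether, and the methyl-bearing carbon forms as both epimers that converge in step 6.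

Step 6
Reactants: 11 (4R)-4-[(tert-butyldimethylsilyl)oxy]-2,2,6-trimethylcyclohexan-1-one
Product: 13 (4R)-4-[(tert-butyldimethylsilyl)oxy]-2,6,6-trimethylcyclohex-1-en-1-yl trifluoromethanesulfonate, via lithium enolate 12 (not isolated)
Conditions: LiN(i-Pr)2 (1.2 equiv), THF, −78 → 0 °C, 1 h; PhNTf2 (1.3 equiv), −78 → 25 °C; aq. NH4Cl
Reagents that add atoms: N-phenylbis(trifluoromethanesulfonimide) (PhNTf2), O=S(=O)(N(c1ccccc1)S(=O)(=O)C(F)(F)F)C(F)(F)F
Why: Enolate O-sulfonylation (enol triflate formation) can only go towards the methyl-bearing carbon because the other alpha-carbon is quaternary, so the C5=C6 enol triflate should form as a single regioisomer.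

Step 7
Reactants: 13 (4R)-4-[(tert-butyldimethylsilyl)oxy]-2,6,6-trimethylcyclohex-1-en-1-yl trifluoromethanesulfonate; 14 (2E)-3-methylpent-2-en-4-yn-1-ol
Product: 15 (2E)-5-{(4R)-4-[(tert-butyldimethylsilyl)oxy]-2,6,6-trimethylcyclohex-1-en-1-yl}-3-methylpent-2-en-4-yn-1-ol
Conditions: 14 (1.3 equiv), Pd(PPh3)4 (5 mol %), CuI (10 mol %), i-Pr2NH (3 equiv), DMF, 25 → 50 °C, Ar
Reagents that add atoms: none
Why: Sonogashira coupling of an alkenyl triflate with a terminal alkyne (zerovalent palladium with CuI co-catalyst) forms C6–C7 with retention of the (E)-alkene of 14, and the free primary alcohol and the silyl ether are inert to it.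

Step 8
Reactants: 15 (2E)-5-{(4R)-4-[(tert-butyldimethylsilyl)oxy]-2,6,6-trimethylcyclohex-1-en-1-yl}-3-methylpent-2-en-4-yn-1-ol
Product: 16 {(2E)-5-[(4R)-4-hydroxy-2,6,6-trimethylcyclohex-1-en-1-yl]-3-methylpent-2-en-4-yn-1-yl}triphenylphosphonium bromide
Conditions: PPh3·HBr (1.3 equiv), MeOH, 0 → 25 °C, 16 h, dark
Reagents that add atoms: triphenylphosphine hydrobromide (PPh3·HBr), [Br-].[PH+](c1ccccc1)(c1ccccc1)c1ccccc1
Why: Acid-mediated conversion of a primary allylic alcohol into its phosphonium salt (PPh3 captures the enyne-stabilised allyl cation at the primary terminus) is standard for polyene building blocks, the same methanolic acid should methanolyse the secondary silyl ether, and the homoallylic secondary alcohol is not ionised, so the stereocentre is kept.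

Step 9
Reactants: 16 {(2E)-5-[(4R)-4-hydroxy-2,6,6-trimethylcyclohex-1-en-1-yl]-3-methylpent-2-en-4-yn-1-yl}triphenylphosphonium bromide; 17 (2E,4E,6E)-2,7-dimethylocta-2,4,6-trienedial
Product: 19 (3R)-3-hydroxy-7,8-didehydro-12'-apo-β-caroten-12'-al, via phosphonium ylide 18 (not isolated)
Conditions: 17 (2 equiv), NaOMe (1.1 equiv), MeOH/CH2Cl2, 0 → 25 °C, Ar, dark; then EtOH, 70 °C, 2 h
Reagents that add atoms: none
Why: Wittig olefination of the semi-stabilised allylic ylide with one aldehyde of the symmetrical dialdehyde (in excess to suppress double reaction) forms C11=C12, and the hindered 11Z isomer should convert to 11E on heating.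

Step 10
Reactants: 19 (3R)-3-hydroxy-7,8-didehydro-12'-apo-β-caroten-12'-al; 20 (1,3-dioxolan-2-ylmethyl)triphenylphosphonium bromide
Product: 23 (3R)-3-hydroxy-7,8-didehydro-10'-apo-β-caroten-10'-al, via phosphonium ylide 21 (not isolated), via dioxolane acetal 22 (not isolated)
Conditions: 20 (2.2 equiv), KOt-Bu (2.2 equiv), THF, 0 °C, 30 min; 19, 0 → 25 °C; then 1 M aq. HCl/THF, 25 °C, 1 h
Reagents that add atoms: water, O
Why: Wittig olefination with an acetal-masked two-carbon ylide followed by acid hydrolysis is a vinylogation that cannot over-homologate because the new aldehyde stays masked until work-up, and the acid should equilibrate the new enal double bond to E.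

Step 11
Reactants: 23 (3R)-3-hydroxy-7,8-didehydro-10'-apo-β-caroten-10'-al; 24 2-(triphenyl-λ5-phosphanylidene)propanal
Product: 25 (3R)-3-hydroxy-7,8-didehydro-8'-apo-β-caroten-8'-al
Conditions: 24 (1.3 equiv), toluene, 80 °C, Ar, dark
Reagents that add atoms: none
Why: Wittig olefination with a stabilised alpha-methyl formyl ylide is E-selective and should stop after one addition because the alpha-methyl enal formed is less electrophilic than 23, which completes the all-E polyenal with the stereocentre untouched.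

## Compound list

1 | ethyl phenyl sulfone | CCS(=O)(=O)c1ccccc1 | starting material
2 | (R)-epibromohydrin, (2R)-2-(bromomethyl)oxirane | BrC[C@H]1CO1 | starting material
3 | (1-lithioethyl) phenyl sulfone | [Li+].C[CH-]S(=O)(=O)c1ccccc1 | intermediate
4 | (2R)-1-bromo-4-(phenylsulfonyl)pentan-2-ol, both epimers at C4 | BrC[C@H](O)CC(C)S(=O)(=O)c1ccccc1 | intermediate
5 | tert-butyl{[(2R)-1-bromo-4-(phenylsulfonyl)pentan-2-yl]oxy}dimethylsilane, both epimers at C4 | BrC[C@H](O[Si](C)(C)C(C)(C)C)CC(C)S(=O)(=O)c1ccccc1 | intermediate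
6 | 2-bromo-2-methylpropanoyl bromide | CC(C)(Br)C(=O)Br | starting material
7 | dimethylketene (2-methylprop-1-en-1-one) | CC(C)=C=O | intermediate
8 | lithium salt of the alpha-sulfonyl carbanion of 5 | [Li+].BrC[C@H](O[Si](C)(C)C(C)(C)C)C[C-](C)S(=O)(=O)c1ccccc1 | intermediate
9 | lithium (6R)-7-bromo-6-[(tert-butyldimethylsilyl)oxy]-2,4-dimethyl-4-(phenylsulfonyl)hept-2-en-3-olate | [Li+].BrC[C@H](O[Si](C)(C)C(C)(C)C)CC(C)(C([O-])=C(C)C)S(=O)(=O)c1ccccc1 | intermediate
10 | (4S)-4-[(tert-butyldimethylsilyl)oxy]-2,2,6-trimethyl-6-(phenylsulfonyl)cyclohexan-1-one, both epimers at C6 | O=C1C(C)(C)C[C@H](O[Si](C)(C)C(C)(C)C)CC1(C)S(=O)(=O)c1ccccc1 | intermediate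
11 | (4R)-4-[(tert-butyldimethylsilyl)oxy]-2,2,6-trimethylcyclohexan-1-one, both epimers at C6 | O=C1C(C)(C)C[C@H](O[Si](C)(C)C(C)(C)C)CC1C | intermediate
12 | lithium (4R)-4-[(tert-butyldimethylsilyl)oxy]-2,6,6-trimethylcyclohex-1-en-1-olate | [Li+].CC1=C([O-])C(C)(C)C[C@H](O[Si](C)(C)C(C)(C)C)C1 | intermediate
13 | (4R)-4-[(tert-butyldimethylsilyl)oxy]-2,6,6-trimethylcyclohex-1-en-1-yl trifluoromethanesulfonate | CC1=C(OS(=O)(=O)C(F)(F)F)C(C)(C)C[C@H](O[Si](C)(C)C(C)(C)C)C1 | intermediate
14 | (2E)-3-methylpent-2-en-4-yn-1-ol | C#C/C(C)=C/CO | starting material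
15 | (2E)-5-{(4R)-4-[(tert-butyldimethylsilyl)oxy]-2,6,6-trimethylcyclohex-1-en-1-yl}-3-methylpent-2-en-4-yn-1-ol | CC1=C(C#C/C(C)=C/CO)C(C)(C)C[C@H](O[Si](C)(C)C(C)(C)C)C1 | intermediate
16 | {(2E)-5-[(4R)-4-hydroxy-2,6,6-trimethylcyclohex-1-en-1-yl]-3-methylpent-2-en-4-yn-1-yl}triphenylphosphonium bromide | CC1=C(C#C/C(C)=C/C[P+](c2ccccc2)(c2ccccc2)c2ccccc2)C(C)(C)C[C@H](O)C1.[Br-] | intermediate
17 | (2E,4E,6E)-2,7-dimethylocta-2,4,6-trienedial | O=C/C(C)=C/C=C/C=C(\C)C=O | starting material
18 | ylide of 16, {(2E)-5-[(4R)-4-hydroxy-2,6,6-trimethylcyclohex-1-en-1-yl]-3-methylpent-2-en-4-yn-1-ylidene}triphenyl-λ5-phosphane | CC1=C(C#C/C(C)=C/C=P(c2ccccc2)(c2ccccc2)c2ccccc2)C(C)(C)C[C@H](O)C1 | intermediate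
19 | (3R)-3-hydroxy-7,8-didehydro-12'-apo-β-caroten-12'-al, (2E,4E,6E,8E,10E)-13-[(4R)-4-hydroxy-2,6,6-trimethylcyclohex-1-en-1-yl]-2,7,11-trimethyltrideca-2,4,6,8,10-pentaen-12-ynal | CC1=C(C#C/C(C)=C/C=C/C(C)=C/C=C/C=C(C)/C=O)C(C)(C)C[C@H](O)C1 | intermediate
20 | (1,3-dioxolan-2-ylmethyl)triphenylphosphonium bromide | [Br-].C1COC(C[P+](c2ccccc2)(c2ccccc2)c2ccccc2)O1 | starting material
21 | (1,3-dioxolan-2-ylmethylidene)triphenyl-λ5-phosphane | C1COC(C=P(c2ccccc2)(c2ccccc2)c2ccccc2)O1 | intermediate
22 | 1,3-dioxolane acetal of 23, new C11'=C12' bond as an E/Z mixture | CC1=C(C#C/C(C)=C/C=C/C(C)=C/C=C/C=C(C)/C=CC2OCCO2)C(C)(C)C[C@H](O)C1 | intermediate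
23 | (3R)-3-hydroxy-7,8-didehydro-10'-apo-β-caroten-10'-al, (2E,4E,6E,8E,10E,12E)-15-[(4R)-4-hydroxy-2,6,6-trimethylcyclohex-1-en-1-yl]-4,9,13-trimethylpentadeca-2,4,6,8,10,12-hexaen-14-ynal | CC1=C(C#C/C(C)=C/C=C/C(C)=C/C=C/C=C(C)/C=C/C=O)C(C)(C)C[C@H](O)C1 | intermediate
24 | 2-(triphenyl-λ5-phosphanylidene)propanal | CC(C=O)=P(c1ccccc1)(c1ccccc1)c1ccccc1 | starting material
25 | (3R)-3-hydroxy-7,8-didehydro-8'-apo-β-caroten-8'-al, (2E,4E,6E,8E,10E,12E,14E)-17-[(4R)-4-hydroxy-2,6,6-trimethylcyclohex-1-en-1-yl]-2,6,11,15-tetramethylheptadeca-2,4,6,8,10,12,14-heptaen-16-ynal | CC1=C(C#C/C(C)=C/C=C/C(C)=C/C=C/C=C(C)/C=C/C=C(\C)C=O)C(C)(C)C[C@H](O)C1 | target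

## Step count and risks

Total steps: 11. Longest linear sequence: 10 steps (steps 1, 2 and 4 to 11; step 3 is a one-step side branch).

Steps most likely to fail:

1. Step 4 (proposed new method). The hindered enolate may alkylate on oxygen instead of carbon, or the enolate may be acylated further by the ketene (onset of anionic ketene oligomerisation). The fallback reverses the order of the two bond formations, uses only known chemistry, sets out from 5 and comes back at 10. The lithium enolate of methyl isobutyrate (LiN(i-Pr)2, THF/DMPU, −78 → 0 °C) is alkylated by the primary bromide of 5 to give methyl (4S)-4-[(tert-butyldimethylsilyl)oxy]-2,2-dimethyl-6-(phenylsulfonyl)heptanoate F1; an ester enolate forms the quaternary carbon without an O-alkylation problem. Deprotonation of F1 at the sulfone (LiN(i-Pr)2, THF, −78 → 0 °C) then closes the ring by intramolecular acylation of the sulfonyl carbanion on the ester, giving 10.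

2. Step 7. Oxidative addition at the alkenyl triflate, which is flanked by a quaternary carbon and a methyl-bearing carbon, may be slow, and oxidative dimerisation of the alkyne may take over. The fallback builds the enyne by acetylide addition and dehydration, sets out from 11 and comes back at 16. Alcohol 14 is silylated (TBSCl, imidazole, DMF) to tert-butyldimethyl{[(2E)-3-methylpent-2-en-4-yn-1-yl]oxy}silane F2. Its lithium acetylide (n-BuLi, CeCl3, THF, −78 °C) is added to ketone 11 to give (4R)-4-[(tert-butyldimethylsilyl)oxy]-1-{(3E)-5-[(tert-butyldimethylsilyl)oxy]-3-methylpent-3-en-1-yn-1-yl}-2,2,6-trimethylcyclohexan-1-ol F3. Dehydration with POCl3 in pyridine, which can only remove the ring hydrogen next to the methyl group because the other neighbour is quaternary, gives tert-butyl{[(2E)-5-{(4R)-4-[(tert-butyldimethylsilyl)oxy]-2,6,6-trimethylcyclohex-1-en-1-yl}-3-methylpent-2-en-4-yn-1-yl]oxy}dimethylsilane F4. Under the conditions of step 8 both silyl ethers of F4 are methanolysed and the primary allylic position is converted to the phosphonium salt 16.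

3. Step 9. The dialdehyde may be olefinated at both ends, and alkene geometry may erode (Z isomer at the new C11=C12 bond, isomerisation at C9=C10 carried over from the acidic salt formation). The fallback replaces the phosphonium ylide by a phosphonate carbanion, sets out from 15 (so it also bypasses step 8) and comes back at 19. An Appel reaction (CBr4, PPh3, CH2Cl2, 0 °C) gives {[(1R)-4-[(3E)-5-bromo-3-methylpent-3-en-1-yn-1-yl]-3,5,5-trimethylcyclohex-3-en-1-yl]oxy}(tert-butyl)dimethylsilane F5 under neutral conditions that keep the 9E geometry. An Arbuzov reaction (P(OEt)3, 90 °C) gives diethyl [(2E)-5-{(4R)-4-[(tert-butyldimethylsilyl)oxy]-2,6,6-trimethylcyclohex-1-en-1-yl}-3-methylpent-2-en-4-yn-1-yl]phosphonate F6. Horner–Wadsworth–Emmons olefination (NaN(SiMe3)2, THF, −78 °C, then 17 in excess) gives the E-configured silyl ether of 19, (2E,4E,6E,8E,10E)-13-{(4R)-4-[(tert-butyldimethylsilyl)oxy]-2,6,6-trimethylcyclohex-1-en-1-yl}-2,7,11-trimethyltrideca-2,4,6,8,10-pentaen-12-ynal F7. Desilylation with HF·pyridine in THF at 0 °C gives 19.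

Further compounds
F1 | step 4 | methyl (4S)-4-[(tert-butyldimethylsilyl)oxy]-2,2-dimethyl-6-(phenylsulfonyl)heptanoate | COC(=O)C(C)(C)C[C@H](O[Si](C)(C)C(C)(C)C)CC(C)S(=O)(=O)c1ccccc1
F2 | step 7 | tert-butyldimethyl{[(2E)-3-methylpent-2-en-4-yn-1-yl]oxy}silane | C#C/C(C)=C/CO[Si](C)(C)C(C)(C)C
F3 | step 7 | (4R)-4-[(tert-butyldimethylsilyl)oxy]-1-{(3E)-5-[(tert-butyldimethylsilyl)oxy]-3-methylpent-3-en-1-yn-1-yl}-2,2,6-trimethylcyclohexan-1-ol | OC1(C#C/C(C)=C/CO[Si](C)(C)C(C)(C)C)C(C)(C)C[C@H](O[Si](C)(C)C(C)(C)C)CC1C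
F4 | step 7 | tert-butyl{[(2E)-5-{(4R)-4-[(tert-butyldimethylsilyl)oxy]-2,6,6-trimethylcyclohex-1-en-1-yl}-3-methylpent-2-en-4-yn-1-yl]oxy}dimethylsilane | CC1=C(C#C/C(C)=C/CO[Si](C)(C)C(C)(C)C)C(C)(C)C[C@H](O[Si](C)(C)C(C)(C)C)C1
F5 | step 9 | {[(1R)-4-[(3E)-5-bromo-3-methylpent-3-en-1-yn-1-yl]-3,5,5-trimethylcyclohex-3-en-1-yl]oxy}(tert-butyl)dimethylsilane | CC1=C(C#C/C(C)=C/CBr)C(C)(C)C[C@H](O[Si](C)(C)C(C)(C)C)C1
F6 | step 9 | diethyl [(2E)-5-{(4R)-4-[(tert-butyldimethylsilyl)oxy]-2,6,6-trimethylcyclohex-1-en-1-yl}-3-methylpent-2-en-4-yn-1-yl]phosphonate | CC1=C(C#C/C(C)=C/CP(=O)(OCC)OCC)C(C)(C)C[C@H](O[Si](C)(C)C(C)(C)C)C1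
F7 | step 9 | (2E,4E,6E,8E,10E)-13-{(4R)-4-[(tert-butyldimethylsilyl)oxy]-2,6,6-trimethylcyclohex-1-en-1-yl}-2,7,11-trimethyltrideca-2,4,6,8,10-pentaen-12-ynal | CC1=C(C#C/C(C)=C/C=C/C(C)=C/C=C/C=C(C)/C=O)C(C)(C)C[C@H](O[Si](C)(C)C(C)(C)C)C1
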